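## Retrosynthetic overview

1. The C2-symmetric tetraene is cut at the central C–C single bond of the butadiene. Two identical (E)-dienylboronates are joined by oxidative homocoupling as the last step.
2. The dienylboronate goes back, by hydroboration and Sonogashira coupling, to a 4-bromocyclohex-3-enol. The oxirane comes from a Shi epoxidation and the carbinol from a CBS reduction of the ketone.
3. Key disconnection: the 2,2-disubstituted 4-bromocyclohex-3-enone comes from a 1-alkenyl-3-bromocyclopent-2-enol. A 1,2-shift of the ring alkenyl carbon expands the five-membered ring to six and sets the quaternary centre.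
4. The cyclopentenol is made from 3-bromocyclopentenone and 2-lithio-6-methylhepta-1,5-diene, which is built from homoprenyl bromide and acetylide.
5. Ring order: the bought cyclopentene becomes the cyclohexene in step 4, the oxirane forms in step 6, and the two halves are joined in step 9.

Assumption: 1, 2, 6 and 14 are catalogue chemicals, and the enantiomer of the cobalt complex is chosen to give the S ketone; the sense is checked in the first run.

## Route

Step 1
Reactants: 1 5-bromo-2-methylpent-2-ene; 2 lithium acetylide–ethane-1,2-diamine complex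
Product: 3 6-methylhept-5-en-1-yne
Conditions: DMSO, 0 °C to rt
Reagents that add atoms: none
Why: This is an SN2 alkylation of an acetylide, in which the unhindered primary bromide is displaced cleanly in DMSO and no stereocentre is involved.

Step 2
Reactants: 3 6-methylhept-5-en-1-yne
Product: 5 2-bromo-6-methylhepta-1,5-diene, via bromoboration adduct 4 (not isolated)
Conditions: B-bromo-9-BBN (1.1 equiv), CH2Cl2, 0 °C; then AcOH, 0 °C to rt
Reagents that add atoms: B-bromo-9-borabicyclo[3.3.1]nonane, BrB1C2CCCC1CCC2
Why: In this haloboration–protodeboronation the B–Br bond adds syn to the terminal alkyne only, with Br on the internal carbon, the trisubstituted alkene is left alone, and acetic acid cleaves the alkenyl C–B bond to give the 2-bromo-1-alkene.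

Step 3
Reactants: 5 2-bromo-6-methylhepta-1,5-diene; 6 3-bromocyclopent-2-en-1-one
Product: 9 (±)-3-bromo-1-(6-methylhepta-1,5-dien-2-yl)cyclopent-2-en-1-ol, via alkenyllithium 7 (not isolated), via lithium alkoxide 8 (not isolated)
Conditions: 5, t-BuLi (2.0 equiv), Et2O, −78 °C; then 6, THF, −78 °C; H2O quench; Et3N-washed silica
Reagents that add atoms: none
Why: Bromine–lithium exchange followed by 1,2-addition of the hard alkenyllithium to the enone carbonyl at −78 °C outruns conjugate addition–elimination and exchange at the ring bromide, and the racemic carbinol centre does not matter because step 4 erases it.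

Step 4
Reactants: 9 (±)-3-bromo-1-(6-methylhepta-1,5-dien-2-yl)cyclopent-2-en-1-ol
Product: 10 (S)-4-bromo-2-methyl-2-(4-methylpent-3-en-1-yl)cyclohex-3-en-1-one
Conditions: [trans-N,N'-bis(3,5-di-tert-butylsalicylidene)cyclohexane-1,2-diaminato]cobalt, C36H52CoN2O2 (10 mol %, the enantiomer that furnishes (S)-10), N-fluoro-2,4,6-trimethylpyridinium triflate (1.5 equiv), PhSiH3 (1.5 equiv), acetone, −30 °C
Reagents that add atoms: none
Why: Proposed new method: this is an enantioconvergent, hydrogen-atom-transfer-initiated radical–polar crossover semipinacol ring expansion, in which the trivalent cobalt hydride formed from the chiral complex, the N–F oxidant and the silane gives H• only to the unhindered 1,1-disubstituted =CH2 (making the methyl group and a tertiary radical), divalent cobalt captures the radical reversibly inside the chiral pocket, one-electron oxidation gives a tetravalent alkylcobalt, and the antiperiplanar ring alkenyl carbon C2 (a better migrating group than the C5 methylene because the charge spreads over a cyclopropylcarbinyl-type bridge) displaces cobalt with inversion, so that the five-membered ring becomes six-membered, the carbinol centre of both enantiomers of 9 is erased as C=O, and the quaternary centre is fixed as S by the catalyst alone; the closest known reaction types are the racemic cobalt-catalysed hydrogen-atom-transfer semipinacol rearrangement of tertiary allylic alcohols and the asymmetric cobalt-catalysed radical–polar crossover hydroalkoxylation, neither shown for an alkenyl shift, for a cyclopentenol-to-cyclohexenone expansion or for an all-carbon quaternary stereocentre.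

Step 5
Reactants: 10 (S)-4-bromo-2-methyl-2-(4-methylpent-3-en-1-yl)cyclohex-3-en-1-one
Product: 12 (1R,2S)-4-bromo-2-methyl-2-(4-methylpent-3-en-1-yl)cyclohex-3-en-1-ol, via catecholborate ester 11 (not isolated)
Conditions: (S)-2-methyl-CBS-oxazaborolidine (20 mol %), catecholborane (1.5 equiv), toluene, −78 °C; aqueous work-up
Reagents that add atoms: none
Why: In this Corey–Bakshi–Shibata reduction the oxazaborolidine tells the quaternary C2 (large) from the C6 methylene (small) and sets C1 as R (OH cis to the long chain) under reagent control, catecholborane at −78 °C does not hydroborate the alkene, and any (R)-ketone present ends up as a separable diastereomer.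

Step 6
Reactants: 12 (1R,2S)-4-bromo-2-methyl-2-(4-methylpent-3-en-1-yl)cyclohex-3-en-1-ol
Product: 13 (1R,2S)-4-bromo-2-{2-[(2R)-3,3-dimethyloxiran-2-yl]ethyl}-2-methylcyclohex-3-en-1-ol
Conditions: D-fructose-derived Shi ketone (30 mol %), 2KHSO5·KHSO4·K2SO4, K2CO3, Bu4NHSO4 (cat.), Na2B4O7 buffer, MeCN–(MeO)2CH2–H2O, 0 °C
Reagents that add atoms: potassium peroxymonosulfate KHSO5, [K+].[O-]S(=O)(=O)OO
Why: In this Shi asymmetric epoxidation the chiral dioxirane attacks the electron-rich trisubstituted side-chain alkene through the spiro transition state to give the R oxirane, while the bromoalkene next to the quaternary carbon is electronically and sterically inert.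

Step 7
Reactants: 13 (1R,2S)-4-bromo-2-{2-[(2R)-3,3-dimethyloxiran-2-yl]ethyl}-2-methylcyclohex-3-en-1-ol; 14 ethynyltrimethylsilane
Product: 16 (1R,2S)-2-{2-[(2R)-3,3-dimethyloxiran-2-yl]ethyl}-4-ethynyl-2-methylcyclohex-3-en-1-ol, via silylated enyne 15 (not isolated)
Conditions: Pd(PPh3)4 (5 mol %), CuI (10 mol %), Et3N, THF, rt to 40 °C, argon; then K2CO3, MeOH, rt
Reagents that add atoms: none
Why: Sonogashira coupling of the unhindered alkenyl bromide is followed in the same flask by methanolytic C–Si cleavage, and the amine and carbonate media leave the oxirane, the free alcohol and all stereocentres untouched.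

Step 8
Reactants: 16 (1R,2S)-2-{2-[(2R)-3,3-dimethyloxiran-2-yl]ethyl}-4-ethynyl-2-methylcyclohex-3-en-1-ol
Product: 18 (1R,2S)-2-{2-[(2R)-3,3-dimethyloxiran-2-yl]ethyl}-2-methyl-4-[(E)-2-(4,4,5,5-tetramethyl-1,3,2-dioxaborolan-2-yl)ethenyl]cyclohex-3-en-1-ol, via O-boryl dienylboronate 17 (not isolated)
Conditions: pinacolborane (2.2 equiv, added first), then Cy2BH (10 mol %), THF, rt; H2O work-up
Reagents that add atoms: pinacolborane, CC1(C)OBOC1(C)C
Why: This dicyclohexylborane-catalysed syn hydroboration of the terminal alkyne puts boron on the terminal carbon and sets the E alkene, the hindered ring alkene and the oxirane do not react, and the O–B bond formed at the alcohol is hydrolysed on work-up.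

Step 9
Reactants: 18 (1R,2S)-2-{2-[(2R)-3,3-dimethyloxiran-2-yl]ethyl}-2-methyl-4-[(E)-2-(4,4,5,5-tetramethyl-1,3,2-dioxaborolan-2-yl)ethenyl]cyclohex-3-en-1-ol (two molecules)
Product: 19 (1R,1'R,2S,2'S)-4,4'-[(1E,3E)-buta-1,3-diene-1,4-diyl]bis(2-{2-[(2R)-3,3-dimethyloxiran-2-yl]ethyl}-2-methylcyclohex-3-en-1-ol)
Conditions: Pd(OAc)2 (5 mol %), K2CO3, THF–MeOH–H2O, air, rt, dark
Reagents that add atoms: none
Why: In this palladium-catalysed aerobic oxidative homocoupling two alkenylboronates transmetalate onto divalent palladium, reductive elimination forms the central C–C bond with retention of both E alkenes, air reoxidises zerovalent palladium, and the basic medium spares the oxiranes and free alcohols.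

## Compound list

1 | 5-bromo-2-methylpent-2-ene | CC(C)=CCCBr | starting material
2 | lithium acetylide–ethane-1,2-diamine complex | [Li]C#C.NCCN | starting material
3 | 6-methylhept-5-en-1-yne | C#CCCC=C(C)C | intermediate
4 | (Z)-9-(2-bromo-6-methylhepta-1,5-dien-1-yl)-9-borabicyclo[3.3.1]nonane | CC(C)=CCC/C(Br)=C/B1C2CCCC1CCC2 | intermediate
5 | 2-bromo-6-methylhepta-1,5-diene | C=C(Br)CCC=C(C)C | intermediate
6 | 3-bromocyclopent-2-en-1-one | O=C1CCC(Br)=C1 | starting material
7 | (6-methylhepta-1,5-dien-2-yl)lithium | [Li]C(=C)CCC=C(C)C | intermediate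
8 | lithium 3-bromo-1-(6-methylhepta-1,5-dien-2-yl)cyclopent-2-en-1-olate (racemic) | [Li+].[O-]C1(C=C(Br)CC1)C(=C)CCC=C(C)C | intermediate
9 | (±)-3-bromo-1-(6-methylhepta-1,5-dien-2-yl)cyclopent-2-en-1-ol | OC1(C=C(Br)CC1)C(=C)CCC=C(C)C | intermediate
10 | (S)-4-bromo-2-methyl-2-(4-methylpent-3-en-1-yl)cyclohex-3-en-1-one | CC(C)=CCC[C@@]1(C)C=C(Br)CCC1=O | intermediate
11 | 2-{[(1R,2S)-4-bromo-2-methyl-2-(4-methylpent-3-en-1-yl)cyclohex-3-en-1-yl]oxy}-1,3,2-benzodioxaborole | CC(C)=CCC[C@@]1(C)C=C(Br)CC[C@H]1OB1Oc2ccccc2O1 | intermediate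
12 | (1R,2S)-4-bromo-2-methyl-2-(4-methylpent-3-en-1-yl)cyclohex-3-en-1-ol (OH cis to the long chain) | CC(C)=CCC[C@@]1(C)C=C(Br)CC[C@H]1O | intermediate
13 | (1R,2S)-4-bromo-2-{2-[(2R)-3,3-dimethyloxiran-2-yl]ethyl}-2-methylcyclohex-3-en-1-ol | CC1(C)O[C@@H]1CC[C@@]1(C)C=C(Br)CC[C@H]1O | intermediate
14 | ethynyltrimethylsilane | C#C[Si](C)(C)C | starting material
15 | (1R,2S)-2-{2-[(2R)-3,3-dimethyloxiran-2-yl]ethyl}-2-methyl-4-[(trimethylsilyl)ethynyl]cyclohex-3-en-1-ol | CC1(C)O[C@@H]1CC[C@@]1(C)C=C(C#C[Si](C)(C)C)CC[C@H]1O | intermediate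
16 | (1R,2S)-2-{2-[(2R)-3,3-dimethyloxiran-2-yl]ethyl}-4-ethynyl-2-methylcyclohex-3-en-1-ol | CC1(C)O[C@@H]1CC[C@@]1(C)C=C(C#C)CC[C@H]1O | intermediate
17 | O-(pinacolatoboryl) ether of 18 | CC1(C)O[C@@H]1CC[C@@]1(C)C=C(/C=C/B2OC(C)(C)C(C)(C)O2)CC[C@H]1OB1OC(C)(C)C(C)(C)O1 | intermediate
18 | (1R,2S)-2-{2-[(2R)-3,3-dimethyloxiran-2-yl]ethyl}-2-methyl-4-[(E)-2-(4,4,5,5-tetramethyl-1,3,2-dioxaborolan-2-yl)ethenyl]cyclohex-3-en-1-ol | CC1(C)O[C@@H]1CC[C@@]1(C)C=C(/C=C/B2OC(C)(C)C(C)(C)O2)CC[C@H]1O | intermediate
19 | CNP0229121.4, (1R,1'R,2S,2'S)-4,4'-[(1E,3E)-buta-1,3-diene-1,4-diyl]bis(2-{2-[(2R)-3,3-dimethyloxiran-2-yl]ethyl}-2-methylcyclohex-3-en-1-ol) | CC1(C)O[C@@H]1CC[C@@]1(C)C=C(/C=C/C=C/C2=C[C@](C)(CC[C@H]3OC3(C)C)[C@H](O)CC2)CC[C@H]1O | target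

## Step count

Total step count: 9.
Longest linear sequence: 9 steps (1 to 19).

## Steps most likely to fail

**Step 4 (the new reaction).** The free tertiary radical can undergo a 1,2-alkenyl shift through a cyclopropylcarbinyl radical outside the chiral pocket, which would lower the ee. The alcohol may also close onto the cationic carbon to give an oxirane. Moderate ee is tolerable, because step 5 turns the minor ketone enantiomer into a separable diastereomer.

The fallback uses known chemistry only. It sets out from 9 and comes back at 12.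
- The established racemic hydrogen-atom-transfer semipinacol rearrangement is run with the achiral complex [N,N'-bis(3,5-di-tert-butylsalicylidene)ethane-1,2-diaminato]cobalt, C32H46CoN2O2, and the same N–F oxidant and silane. It gives the racemic ketone F1.
- Reduction of the racemate with (S)-2-methyl-CBS-oxazaborolidine and catecholborane sets C1 as R in both enantiomers. Besides 11, this forms the catecholborate ester of the (1R,2R)-alcohol F2.
- Hydrolysis gives 12 and the (1R,2R)-alcohol F3. These are diastereomers and are separated on silica gel. The maximum yield is 50 %.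

**Step 5.** The ketone is flanked by a quaternary carbon, so the reduction may be slow or poorly selective.

The fallback sets out from 10 and comes back at 12.
- NaBH4 with CeCl3·7H2O in MeOH at −40 °C reduces 10 without facial control.
- It gives 12 and the (1S,2S)-epimeric alcohol F4, which are separated by chromatography.
- F4 is oxidised back to 10 with Dess–Martin periodinane and recycled, so the material is funnelled to 12 by separation and recycling rather than by catalyst control.

**Step 9.** The tetraene is sensitive to air and light. The boronate can also be lost by protodeboronation or by peroxide oxidation under aerobic palladium catalysis.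

The fallback sets out from 18 and comes back at 19.
- Half of 18 is treated with NaOH and I2 in THF at 0 °C. This iododeboronation proceeds with retention and gives the (E)-dienyl iodide F5.
- F5 is joined to the other half of 18 by a Suzuki–Miyaura cross-coupling (Pd(PPh3)4, aqueous NaOH, THF, rt, argon, dark).
- The central bond is then made without any oxidant.

## Further compounds

F1 | step 4 | racemic 4-bromo-2-methyl-2-(4-methylpent-3-en-1-yl)cyclohex-3-en-1-one | CC(C)=CCCC1(C)C=C(Br)CCC1=O
F2 | step 4 | 2-{[(1R,2R)-4-bromo-2-methyl-2-(4-methylpent-3-en-1-yl)cyclohex-3-en-1-yl]oxy}-1,3,2-benzodioxaborole | CC(C)=CCC[C@]1(C)C=C(Br)CC[C@H]1OB1Oc2ccccc2O1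
F3 | step 4 | (1R,2R)-4-bromo-2-methyl-2-(4-methylpent-3-en-1-yl)cyclohex-3-en-1-ol | CC(C)=CCC[C@]1(C)C=C(Br)CC[C@H]1O
F4 | step 5 | (1S,2S)-4-bromo-2-methyl-2-(4-methylpent-3-en-1-yl)cyclohex-3-en-1-ol | CC(C)=CCC[C@@]1(C)C=C(Br)CC[C@@H]1O
F5 | step 9 | (1R,2S)-2-{2-[(2R)-3,3-dimethyloxiran-2-yl]ethyl}-4-[(E)-2-iodoethenyl]-2-methylcyclohex-3-en-1-ol | CC1(C)O[C@@H]1CC[C@@]1(C)C=C(/C=C/I)CC[C@H]1O
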